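The 1,4-relationship across ring B between C8 (methyl C17) and C5 (bonded to the gem-dimethyl carbon C4) is the methyl/isopropyl pattern of a p-menthane. (R)-Carvone can therefore serve as ring B, with C17, C4 and both C4 methyls already in place. The plan rests on disconnecting C3–C4. In the key step, hydrogen-atom transfer to the isopropenyl group creates a tertiary C4 radical that closes ring A 6-endo onto a vinyl sulfone. This forges quaternary C4 and the trans-decalin in one operation. The precursor is carvone carrying at C10 a methyl group and, trans to the isopropenyl group, a 2-(phenylsulfonyl)allyl arm (C1–C3). Cross-coupling at C9 and a singlet-oxygen relay then add the side chain and the 6β,7α-oxygens.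

Key step: step 3

Remark: labdane numbering (α = face opposite the C10 methyl) is used from compound 6 on; C2 of the sulfones and C6 of 3 are epimer mixtures and are left undefined in the SMILES; 1, 4 and 10 are taken to be catalogue chemicals.

Step 1
Reactants: 1 (R)-(−)-carvone
Product: 3 (5R)-6-methylcarvone as a C6 epimer mixture, via carvone lithium dienolate 2 (not isolated)
Conditions: LDA, THF, −78 °C; MeI, −78 → 0 °C
Reagents that add atoms: iodomethane, CI; lithium diisopropylamide, [Li+].CC(C)[N-]C(C)C (lithium stays only in 2)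
Why: Kinetic deprotonation of the enone at the α′-CH2 (future C10) gives the cross-conjugated enolate, which undergoes a standard SN2 enolate methylation; the new centre forms as an epimer mixture, which does not matter because step 2 makes it planar again.

Step 2
Reactants: 3 (5R)-6-methylcarvone; 4 2,3-bis(phenylsulfonyl)prop-1-ene
Product: 6 (5S,6S)-2,6-dimethyl-6-[2-(phenylsulfonyl)prop-2-en-1-yl]-5-(prop-1-en-2-yl)cyclohex-2-en-1-one, via tetrasubstituted lithium enolate 5 (not isolated)
Conditions: LDA, THF/DMPU, −78 → 0 °C; cannulated into 4 (1.2 equiv), THF, −78 → −20 °C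
Reagents that add atoms: lithium diisopropylamide, [Li+].CC(C)[N-]C(C)C (lithium stays only in 5)
Why: Enolate alkylation by conjugate addition–elimination (SN2′), in which the enolate adds to the CH2= terminus of the activated allyl sulfone and phenylsulfinate is expelled; the electrophile approaches the face opposite the neighbouring isopropenyl group, so the C10 methyl ends up cis to it (10β), and inverse addition limits proton transfer and double addition.

Step 3
Reactants: 6 (5S,6S)-2,6-dimethyl-6-[2-(phenylsulfonyl)prop-2-en-1-yl]-5-(prop-1-en-2-yl)cyclohex-2-en-1-one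
Product: 7 (4aS,8aS)-2,5,5,8a-tetramethyl-7-(phenylsulfonyl)-4a,5,6,7,8,8a-hexahydronaphthalen-1(4H)-one (trans-decalin 7-en-9-one, 5α-H, 10β-CH3, both C2 epimers)
Conditions: Fe(acac)3 (30 mol %), PhSiH3 (2.5 equiv, slow addition), EtOH/ethylene glycol 5:1 (0.02 M), Ar, 60 °C
Reagents that add atoms: none
Why: An iron hydride formed from Fe(acac)3 and PhSiH3 delivers a hydrogen atom to the CH2 terminus of the isopropenyl group, the resulting nucleophilic tertiary C4 radical adds to the unsubstituted terminus (C3) of the vinyl sulfone, and the α-sulfonyl radical at C2 is reduced by iron(II) and protonated by ethanol. The closest known reaction type is the iron-catalysed reductive olefin coupling (MHAT-initiated Giese addition) in its intramolecular form. Ring A closes 6-endo-trig, because 5-exo attack would have to strike the fully substituted, sulfonyl-bearing C2 and would leave an unstabilised primary radical. C4 becomes quaternary but is not stereogenic, the trans fusion is inherited from C5 and C10 of 6 (whose two reacting arms are trans and can both be equatorial on the cyclohexenone), and the only new stereocentre, C2, is set without control in the final protonation and is erased in step 8. The selectivity needed is hydrogen-atom delivery to the isopropenyl group rather than to the two electron-poor alkenes, which is secured because this is the only electron-neutral 1,1-disubstituted alkene, while dilution and slow silane addition keep bimolecular quenching of the radical slower than ring closure.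

Step 4
Reactants: 7 trans-decalin 7-en-9-one sulfone
Product: 9 (4aS,8aS)-2,5,5,8a-tetramethyl-7-(phenylsulfonyl)-4a,5,6,7,8,8a-hexahydronaphthalen-1-yl triflate (6,8-dien-9-yl triflate), via potassium dienolate 8 (not isolated)
Conditions: KHMDS (1.15 equiv), THF, −78 → −40 °C; PhNTf2, −78 → 0 °C
Reagents that add atoms: N-phenylbis(trifluoromethanesulfonimide), O=S(=O)(N(c1ccccc1)S(=O)(=O)C(F)(F)F)C(F)(F)F; potassium hexamethyldisilazide, [K+].C[Si](C)(C)[N-][Si](C)(C)C (potassium stays only in 8)
Why: γ-Deprotonation and O-sulfonylation of an extended dienolate, regiodefined because C10 is quaternary and only C6–H is vinylogously acidic; the far less acidic sulfone α-proton cannot retain the charge against a silazide base, so the material funnels to the dienolate.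

Step 5
Reactants: 10 (E)-3-methylpent-2-en-4-yn-1-ol
Product: 11 (E)-3-methylpent-2-en-4-ynyl TBDPS ether
Conditions: TBDPSCl, imidazole, CH2Cl2, 0 °C → rt
Reagents that add atoms: tert-butyl(chloro)diphenylsilane, CC(C)(C)[Si](Cl)(c1ccccc1)c1ccccc1
Why: Imidazole-promoted silylation of a primary alcohol; TBDPS should survive aqueous carbonate, sodium amalgam, DBU, borohydride, perrhenate and acylation, and it can later be removed by fluoride without touching acetates.

Step 6
Reactants: 11 (E)-3-methylpent-2-en-4-ynyl TBDPS ether
Product: 12 (E)-3-methylpenta-2,4-dienyl TBDPS ether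
Conditions: H2 (1 atm), Lindlar catalyst, quinoline, hexane/EtOAc, rt, stopped at 1 equiv H2
Reagents that add atoms: none
Why: Lindlar semihydrogenation, in which the terminal alkyne binds the poisoned palladium surface much more strongly than the diene product, so uptake can be halted at the vinyl stage with the purchased E alkene untouched.

Step 7
Reactants: 12 (E)-3-methylpenta-2,4-dienyl TBDPS ether; 9 6,8-dien-9-yl triflate
Product: 14 2ξ-(phenylsulfonyl)labda-6,8,13E-trien-15-yl TBDPS ether, via B-alkyl-9-BBN 13 (not isolated)
Conditions: 9-BBN, THF, 0 °C → rt; then 9, Pd(dppf)Cl2·CH2Cl2, AsPh3, Cs2CO3, DMF/THF/H2O (degassed), 50 °C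
Reagents that add atoms: 9-borabicyclo[3.3.1]nonane, C1CC2CCCC(C1)B2 (the boron cage stays only in 13; only hydrogen remains in 14)
Why: B-alkyl Suzuki–Miyaura coupling, in which 9-BBN adds anti-Markovnikov to the only monosubstituted alkene of the diene and the primary borane transfers its alkyl group to the dienyl-palladium species from 9, forming C9–C11 with all alkene geometries retained and no new stereocentre.

Step 8
Reactants: 14 2ξ-(phenylsulfonyl)labda-6,8,13E-trien-15-yl TBDPS ether
Product: 15 labda-6,8,13E-trien-15-yl TBDPS ether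
Conditions: 6 % Na(Hg), Na2HPO4, MeOH/THF, −20 → 0 °C
Reagents that add atoms: none
Why: Reductive desulfonylation by single-electron transfer cleaves the alkyl–sulfonyl bond under buffered conditions that leave the unactivated diene, the trisubstituted alkene and the silyl ether alone; both C2 epimers converge on one compound.

Step 9
Reactants: 15 labda-6,8,13E-trien-15-yl TBDPS ether
Product: 17 9α-hydroxy-6-oxolabda-7,13E-dien-15-yl TBDPS ether, via 6α,9α-endoperoxide 16 (not isolated)
Conditions: O2, tetraphenylporphyrin (cat.), visible light, CH2Cl2, −78 °C; Ar purge; DBU, −78 → 0 °C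
Reagents that add atoms: dioxygen, O=O
Why: Singlet-oxygen [4+2] cycloaddition to the s-cis-locked ring-B diene (much faster than the ene reaction of the inductively deactivated side-chain alkene) occurs on the α face because the C10 and 4β methyls block the β face, setting 9α-O, and the Kornblum–DeLaMare rearrangement can only remove the C6 hydrogen, so the ketone forms at C6 and the tertiary alcohol at C9 without the peroxide being isolated.

Step 10
Reactants: 17 9α-hydroxy-6-oxolabda-7,13E-dien-15-yl TBDPS ether
Product: 18 6β,9α-dihydroxylabda-7,13E-dien-15-yl TBDPS ether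
Conditions: NaBH4, CeCl3·7H2O, MeOH, −78 → −20 °C; NaHCO3 quench
Reagents that add atoms: none
Why: Luche 1,2-reduction, in which hydride reaches C6 from the open α face because the axial C10 and 4β methyls screen the β face, giving the axial 6β-alcohol.

Step 11
Reactants: 18 6β,9α-dihydroxylabda-7,13E-dien-15-yl TBDPS ether
Product: 19 6β,7α-dihydroxylabda-8,13E-dien-15-yl TBDPS ether
Conditions: Ph3SiOReO3 (5 mol %), Et2O, −50 °C
Reagents that add atoms: none
Why: Rhenium(VII)-catalysed 1,3-transposition of an allylic alcohol through a cyclic [3,3] shift of the perrhenate ester, which is suprafacial and so turns 9α-O into 7α-O (anti to 6β-OH); the equilibrium is pulled by formation of the tetrasubstituted C8=C9 alkene and relief of crowding next to C10, while the alternative shift of the 6β-hydroxyl is uphill and reversible.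

Step 12
Reactants: 19 6β,7α-dihydroxylabda-8,13E-dien-15-yl TBDPS ether
Product: 20 6β,7α-diacetoxylabda-8,13E-dien-15-yl TBDPS ether
Conditions: Ac2O (excess), Et3N, DMAP, CH2Cl2, rt → 40 °C
Reagents that add atoms: acetic anhydride, CC(=O)OC(C)=O
Why: DMAP-catalysed acylation breaks only O–H bonds, so both configurations are retained; the crowded axial 6β-hydroxyl needs excess reagent and warming.

Step 13
Reactants: 20 6β,7α-diacetoxylabda-8,13E-dien-15-yl TBDPS ether
Product: 21 6β,7α-diacetoxylabda-8,13E-dien-15-ol, (5S,6S,7S,10S), target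
Conditions: HF·pyridine, pyridine/THF, 0 °C → rt
Reagents that add atoms: none
Why: Fluoride-driven Si–O cleavage under buffered, weakly acidic conditions removes the silyl group without the acetate hydrolysis or migration that basic fluoride could cause, and no stereocentre is touched.

Compound list
1 | (R)-(−)-carvone | CC1=CC[C@H](CC1=O)C(C)=C | starting material
2 | carvone lithium dienolate (cross-conjugated, not isolated) | [Li+].CC1=CC[C@H](C=C1[O-])C(C)=C | intermediate
3 | (5R)-6-methylcarvone, C6 epimer mixture | CC1=CC[C@H](C(C)C1=O)C(C)=C | intermediate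
4 | 2,3-bis(phenylsulfonyl)prop-1-ene | C=C(CS(=O)(=O)c1ccccc1)S(=O)(=O)c1ccccc1 | starting material
5 | tetrasubstituted lithium enolate of 3 (not isolated) | [Li+].CC1=CC[C@H](C(C)=C1[O-])C(C)=C | intermediate
6 | (5S,6S)-2,6-dimethyl-6-[2-(phenylsulfonyl)prop-2-en-1-yl]-5-(prop-1-en-2-yl)cyclohex-2-en-1-one | C1C=C(C)C(=O)[C@@](C)(CC(=C)S(=O)(=O)c2ccccc2)[C@@H]1C(C)=C | intermediate
7 | (4aS,8aS)-2,5,5,8a-tetramethyl-7-(phenylsulfonyl)-4a,5,6,7,8,8a-hexahydronaphthalen-1(4H)-one, both sulfone epimers | C1C=C(C)C(=O)[C@@]2(C)CC(S(=O)(=O)c3ccccc3)CC(C)(C)[C@H]12 | intermediate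
8 | potassium 6,8-dienolate of 7 (not isolated) | [K+].C1=CC(C)=C([O-])[C@@]2(C)CC(S(=O)(=O)c3ccccc3)CC(C)(C)[C@H]12 | intermediate
9 | 6,8-dien-9-yl triflate of the decalin sulfone | C1=CC(C)=C(OS(=O)(=O)C(F)(F)F)[C@@]2(C)CC(S(=O)(=O)c3ccccc3)CC(C)(C)[C@H]12 | intermediate
10 | (E)-3-methylpent-2-en-4-yn-1-ol | C#C/C(C)=C/CO | starting material
11 | (E)-3-methylpent-2-en-4-ynyl TBDPS ether | C#C/C(C)=C/CO[Si](C(C)(C)C)(c1ccccc1)c1ccccc1 | intermediate
12 | (E)-3-methylpenta-2,4-dienyl TBDPS ether | C=C/C(C)=C/CO[Si](C(C)(C)C)(c1ccccc1)c1ccccc1 | intermediate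
13 | B-[(E)-5-(TBDPS-oxy)-3-methylpent-3-enyl]-9-BBN (not isolated) | C1CC2CCCC(C1)B2CC/C(C)=C/CO[Si](C(C)(C)C)(c1ccccc1)c1ccccc1 | intermediate
14 | 2ξ-(phenylsulfonyl)labda-6,8,13E-trien-15-yl TBDPS ether | C1=CC(C)=C(CC/C(C)=C/CO[Si](C(C)(C)C)(c4ccccc4)c4ccccc4)[C@@]2(C)CC(S(=O)(=O)c3ccccc3)CC(C)(C)[C@H]12 | intermediate
15 | labda-6,8,13E-trien-15-yl TBDPS ether | C1=CC(C)=C(CC/C(C)=C/CO[Si](C(C)(C)C)(c3ccccc3)c3ccccc3)[C@@]2(C)CCCC(C)(C)[C@H]12 | intermediate
16 | 6α,9α-epidioxylabda-7,13E-dien-15-yl TBDPS ether (not isolated) | O1O[C@H]2C=C(C)[C@]1(CC/C(C)=C/CO[Si](C(C)(C)C)(c4ccccc4)c4ccccc4)[C@@]3(C)CCCC(C)(C)[C@H]23 | intermediate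
17 | 9α-hydroxy-6-oxolabda-7,13E-dien-15-yl TBDPS ether | O=C1C=C(C)[C@](O)(CC/C(C)=C/CO[Si](C(C)(C)C)(c3ccccc3)c3ccccc3)[C@@]2(C)CCCC(C)(C)[C@H]12 | intermediate
18 | 6β,9α-dihydroxylabda-7,13E-dien-15-yl TBDPS ether | O[C@@H]1C=C(C)[C@](O)(CC/C(C)=C/CO[Si](C(C)(C)C)(c3ccccc3)c3ccccc3)[C@@]2(C)CCCC(C)(C)[C@H]12 | intermediate
19 | 6β,7α-dihydroxylabda-8,13E-dien-15-yl TBDPS ether | O[C@@H]1[C@@H](O)C(C)=C(CC/C(C)=C/CO[Si](C(C)(C)C)(c3ccccc3)c3ccccc3)[C@@]2(C)CCCC(C)(C)[C@H]12 | intermediate
20 | 6β,7α-diacetoxylabda-8,13E-dien-15-yl TBDPS ether | CC(=O)O[C@@H]1[C@@H](OC(C)=O)C(C)=C(CC/C(C)=C/CO[Si](C(C)(C)C)(c3ccccc3)c3ccccc3)[C@@]2(C)CCCC(C)(C)[C@H]12 | intermediate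
21 | 6β,7α-diacetoxylabda-8,13E-dien-15-ol (CNP0187815.1) | CC(=O)O[C@@H]1[C@@H](OC(C)=O)C(C)=C(CC/C(C)=C/CO)[C@@]2(C)CCCC(C)(C)[C@H]12 | target

Total step count: 13. Longest linear sequence: 11 (steps 1–4 and 7–13); steps 5 and 6 form the two-step side branch.

Steps most likely to fail

1. Step 7. Oxidative addition and transmetalation at C9, wedged between quaternary C10 and the methyl-bearing C8, may be too slow for an sp3 boron partner. S–O cleavage of the triflate and protodeboronation could then take over. The fallback sets out from 9 and returns at 14, and it moves the sp3–sp2 coupling to an unhindered site.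
   - A Stille coupling of 9 with the small sp2 partner tributyl(vinyl)stannane (Pd2(dba)3, AsPh3, LiCl, NMP) should give the 9-vinyl trienyl sulfone F1.
   - 9-BBN then adds to the only monosubstituted alkene of that compound to give the C12 borane F2.
   - Separately, but-2-yn-1-ol is silylated to but-2-ynyl TBDPS ether F3. Hydrozirconation–iodination (Cp2Zr(H)Cl, then I2) gives (E)-3-iodobut-2-enyl TBDPS ether F4; syn addition places iodine trans to the CH2O group.
   - Suzuki–Miyaura coupling of the borane with this iodide (Pd(dppf)Cl2, Cs2CO3) forms C12–C13 with retention and delivers 14 with the 13E geometry.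

2. Step 3. Hydrogen may be delivered to the C4 radical before ring closure (net hydrogenation of the isopropenyl group), or hydrogen-atom transfer to the vinyl sulfone or the enone may compete. The fallback sets out from 6 and returns at 7, and it separates radical generation from alkene chemoselectivity.
   - Markovnikov hydrobromination of the isopropenyl group (HBr, AcOH, 0 °C, the classical behaviour of carvone) should give the tertiary bromide F5.
   - Bromine abstraction under tin hydride conditions (Bu3SnH added slowly, AIBN, benzene, 80 °C) produces the same C4 radical at low hydrogen-donor concentration. The 6-endo Giese closure onto the vinyl sulfone then follows, and hydrogen abstraction finishes the sequence.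

3. Step 11. The perrhenate ester may ionise to a free allyl cation, causing loss of facial fidelity at C7 and dehydration of ring B. The fallback sets out from 18 and returns at 20, bypassing 19.
   - Selective acetylation of the secondary alcohol (Ac2O, DMAP, Et3N; the tertiary 9α-hydroxyl does not react) gives the 6β-monoacetate F6.
   - Anhydrous acetolysis (AcOH/Ac2O, catalytic TsOH, 0 °C) ionises the tertiary allylic C9–O bond on purpose. The 6β-acetoxy group bridges to the β face of C7 by neighbouring-group participation.
   - External acetate then opens at the allylic C7 from the α face in a Prévost-type trans-diaxial manner, giving the 6β,7α-diacetate with the C8=C9 alkene.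

Further compounds
F1 | step 7 | 9-vinyl-6,8-dienyl decalin sulfone (C11=C12 vinyl on C9) | C1=CC(C)=C(C=C)[C@@]2(C)CC(S(=O)(=O)c3ccccc3)CC(C)(C)[C@H]12
F2 | step 7 | C12 9-BBN borane of F1 | C1=CC(C)=C(CCB4C5CCCC4CCC5)[C@@]2(C)CC(S(=O)(=O)c3ccccc3)CC(C)(C)[C@H]12
F3 | step 7 | but-2-ynyl TBDPS ether | CC#CCO[Si](C(C)(C)C)(c1ccccc1)c1ccccc1
F4 | step 7 | (E)-3-iodobut-2-enyl TBDPS ether | I/C(C)=C/CO[Si](C(C)(C)C)(c1ccccc1)c1ccccc1
F5 | step 3 | (5R,6S)-5-(2-bromopropan-2-yl)-2,6-dimethyl-6-[2-(phenylsulfonyl)prop-2-en-1-yl]cyclohex-2-en-1-one | C1C=C(C)C(=O)[C@@](C)(CC(=C)S(=O)(=O)c2ccccc2)[C@@H]1C(C)(C)Br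
F6 | step 11 | 6β-acetoxy-9α-hydroxylabda-7,13E-dien-15-yl TBDPS ether | CC(=O)O[C@@H]1C=C(C)[C@](O)(CC/C(C)=C/CO[Si](C(C)(C)C)(c3ccccc3)c3ccccc3)[C@@]2(C)CCCC(C)(C)[C@H]12
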